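The constant I carry is the pairing constant: the rate of electrophile loss divided by the product of the electrophile and nucleophile concentrations, usually called the second-order rate constant.

in all of them: electrophile 0.50 M
- theta: nucleophile 1.2 equiv; free base 0.74 equiv; run made earlier
- delta: nucleophile 1.2 equiv; free base 1.5 equiv; run made earlier
- zeta: nucleophile 1.2 equiv; free base 2.6 equiv; run made earlier
- grey: nucleophile 1.20 equiv; free base 0.800 equiv; time 3.0 min
- red: nucleophile 1.20 equiv; free base 1.60 equiv; time 3.0 min
- teal: nucleophile 1.20 equiv; free base 3.20 equiv; time 3.0 min

- theta (time / s: electrophile / %, target / %): 10.0: 95, 5; 20.0: 94, 8; 40.0: 86, 10; 60.0: 81, 13; 120: 73, 18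
- delta (time / s: electrophile / %, target / %): 12.0: 96, 4; 30.0: 84, 7; 60.0: 82, 14; 90.0: 77, 15; 120: 72, 19
- zeta (time / s: electrophile / %, target / %): 25.0: 93, 8; 50.0: 84, 10; 80.0: 80, 15; 90.0: 77, 19; 120: 71, 18

(each reading ± 1.5 percentage points)



- part of the electrophile that has reacted at the end, grey
- part of the electrophile that has reacted at the end, red
- part of the electrophile that has reacted at the end, teal
- what raising the equivalents of free base from its lowest to its highest value here does to the part of the electrophile that has reacted (changes below 5 percentage points count as none) (it falls / no change / it rises)

At the last reading, 120 s, the theta, delta and zeta runs keep 73%, 72% and 71% of their electrophile. That is a spread of 2 percentage points against a scatter of 1.5 points, while free base goes from 0.74 equiv to 2.6 equiv. I therefore pool the runs: as read, 28.0% has reacted on average by then.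

I assume that electrophile and nucleophile fall one for one, so I follow the ratio of nucleophile to electrophile. Measured against its starting value, the logarithm of that ratio then grows steadily, with a slope equal to the constant times the nucleophile excess in moles per litre. The pooled figure gives a constant of 0.00523 L mol⁻¹ s⁻¹.

Over 3.0 min the ratio then grows by a factor of 1.10, which means 37.2% reacted. I take this for all three flasks, though teal's 3.20 equiv lies beyond the runs.

The forecast gives 37%, 37% and 37% for grey, red and teal, with no change, since the rate “looks zero order in base”.

The flasks give 36.9% for grey, 37.8% for red and 38.9% for teal, a change of 2 points, so the trend is no change. My figure lies 0.60 points below red.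

    acid set free + free base ⇌ salt of the base (K = 2400 L mol⁻¹, k = 0.490 L mol⁻¹ s⁻¹)
    electrophile + nucleophile → acid set free + target (k = 0.00630 L mol⁻¹ s⁻¹)
    acid set free → by-product carried off (k = 0.00370 s⁻¹)
    crystals ⇌ acid set free, rate k4*(cs4 - [acid set free]) while solid is left; crystals form when [acid set free] > cs4 (solubility = 0.270 M, k = 0.190 s⁻¹)
    target ⇌ isomer of the product (K = 1.70, k = 0.0110 s⁻¹)
    nucleophile + acid set free ⇌ protonated nucleophile, settled at all times (K = 120 L mol⁻¹)

In red at the end, the half-life of electrophile by its step with nucleophile is 5.6 min, while the half-life of target by its forward step into isomer of the product alone is shorter, 1.1 min. At that moment red makes target 1.29 times faster than it uses it up, each step taken net, and holds 19.6% target beside 18.1% isomer of the product.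

Take red's neighbour with 4.80 equiv of nucleophile. There my constant makes the ratio grow by a factor of 5.99, which means 86.3% reacted. The computed flask gives 87.4%.

The runs come from a simulation for an exercise; noise was put on by code.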